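The numbers in the tables were computed for an exercise; scatter was added.

Over the first half-day, the earlier runs make little target; the interest lies in how the curve bends afterwards, and in the charge of precatalyst.

| setting | alpha | zeta | delta | flask |
|---|---|---|---|---|
| starting material | 1 M | 1 M | 1.5 M | 1.0 M |
| second substrate | 0.50 M | 0.50 M | 0.50 M | 0.500 M |
| precatalyst | 1.3 mM | 3 mM | 2 mM | 2.0 mM |
| remark | run made earlier | run made earlier | run made earlier |  |

| run | time / h | target / % |
|---|---|---|
| alpha | 2.00 | 2 |
| alpha | 6.00 | 0 |
| alpha | 12.0 | 4 |
| alpha | 20.0 | 6 |
| alpha | 25.0 | 9 |
| zeta | 2.00 | 2 |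
| zeta | 6.00 | 4 |
| zeta | 12.0 | 5 |
| zeta | 20.0 | 16 |
| zeta | 25.0 | 22 |
| delta | 2.00 | 4 |
| delta | 4.00 | 1 |
| delta | 8.00 | 2 |
| delta | 12.0 | 3 |
| delta | 25.0 | 11 |

(scatter of a reading: 1.5 percentage points)

- factor on the rate of making target when 30% of the starting material are converted if second substrate is charged twice over
- factor on the rate when 30% of the starting material are converted if precatalyst is charged at 0.40 mM instead

- no earlier run changes the charge of second substrate; that part of a forecast is a guess

Let the turnover rate T be the rate of making target per unit of catalyst charged. Pooling the alpha and zeta runs up to 12.0 h gives a slope of only 1.74 /h. Between 20.0 h and 25.0 h the same runs give a late slope, the turnover rate T = 4.19 /h, which is faster than the early slope. This reading carries an uncertainty of about a third of its value.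

By 25.0 h the pooled runs have made 72.1 turnovers per catalyst. The late line, traced back, therefore meets zero at a knee near 7.78 h. For the flask, this reckoning has that line rise at 8.37 mM/h and reach 14.4% at 25.0 h.

If T holds at both charges, the rate at equal conversion follows the charge, so this reckoning gives a factor of 0.200. For second substrate it offers no number, since no run varies it.

The forecast differs, with 0.42 for the smaller charge, and reads the runs to mean that “something active builds up, by slow activation or autocatalysis”; for the doubled second substrate it guesses 2.

The simulation gives 0.198 for the smaller charge and 0.955 for the doubled second substrate.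

    catalyst intermediate B → free catalyst + second product (k = 3.90 /min)
    second substrate + free catalyst ⇌ catalyst intermediate B (K = 27.0 /M, k = 2.20 /M/min)
    catalyst intermediate A → free catalyst + target (k = 0.120 /min)
    starting material + free catalyst ⇌ catalyst intermediate A (K = 3.00 /M, k = 0.380 /M/min)
    2 starting material → homo dimer (k = 1.80 × 10⁻⁴ /M/min)
    precatalyst → free catalyst (k = 0.00280 /min)

In the flask at 12.5 h, homo dimer holds 20.4% of the starting material charged, more than target at 5.41%. At 14.8 h the flask makes target at 0.00653 M/h, which is 0.780 of T times its charge. With precatalyst at 0.40 mM, the rate at 30% conversion of starting material is 1.29 mM/h, which is 0.771 of T times that charge.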